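**Plan**

- Labels: ring B = C5(=C4Me2)–C6–C7–C8(H)–C9(Me)–C10(H, chain C1–C3); ring C = C8–C9–C11–C12–C13(H, Me)–C14(Me, CH2Ar); C15 = benzylic CH2.
- Retrosynthesis: the quinone comes from a 2,6-dialkylphenol, C5=C4 from a C5 ketone, and the C5 ketone and the C10–C1 bond from the alkenyl triflate of a bicyclic enone C10(=O)–C5=C6.
- That enone is cut at C8–C9 and C5–C6 together. Carbonyl C10 with its two α-carbons C9 and C5 is a 1,3-dinucleophile and C8=C7–C6H=O a 1,3-dielectrophile, so ring B is the [3+3] sum of a ketone and an enal. Because C8–C9 is also the last bond of ring C, the precursor is an open-chain keto enal; the C10 carbonyl is the helper and is removed afterwards.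
- Forward: quaternary C14 by two alkylations of a chiral butyrolactone; the chain by selenolate opening, Giese addition and Wittig olefination; ring C (Michael) then ring B (aldol condensation) in one flask; then the C10 chain, the C5 ketone, the isopropylidene group and the quinone.
- Stereochemistry: C13 is bought; C14 follows by anti alkylation; C8 and C9 arise together in the bicyclization under control of C13/C14; C10 comes from hydroboration anti to the C9 methyl.

Key step: step 9

Remark: (R)-4-methyldihydrofuran-2(3H)-one is taken as a purchasable chiral-pool lactone; Ar = 2-methoxy-3-methylphenyl serves as the masked methylbenzoquinone.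

**Route**

Step 1
Reactants: 1 2,6-dimethylanisole
Product: 2 1-(bromomethyl)-2-methoxy-3-methylbenzene
Conditions: N-bromosuccinimide (1.0 equiv), AIBN (cat.), PhCF3, 85 °C
Reagents that add atoms: N-bromosuccinimide, O=C1CCC(=O)N1Br
Why: Wohl–Ziegler radical bromination of one benzylic methyl group; the methoxy group, twisted out of the ring plane by its two ortho substituents, activates the ring little, which favors side-chain over ring bromination.

Step 2
Reactants: 3 (R)-4-methyldihydrofuran-2(3H)-one; 2 1-(bromomethyl)-2-methoxy-3-methylbenzene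
Product: 5 (3R,4R)-3-(2-methoxy-3-methylbenzyl)-4-methyldihydrofuran-2(3H)-one, via lithium lactone enolate 4 (not isolated)
Conditions: LiN(i-Pr)2, THF, −78 °C; then 2, −78 → −20 °C
Reagents that add atoms: none
Why: Alkylation of the lithium lactone enolate by the benzylic bromide (SN2), the arylmethyl group entering trans to the C13 methyl; this center is planarized again in step 3, so only the purchased C13 center matters here.

Step 3
Reactants: 5 (3R,4R)-3-(2-methoxy-3-methylbenzyl)-4-methyldihydrofuran-2(3H)-one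
Product: 7 (3S,4R)-3-(2-methoxy-3-methylbenzyl)-3,4-dimethyldihydrofuran-2(3H)-one, via lithium benzyl-lactone enolate 6 (not isolated)
Conditions: LiN(i-Pr)2, THF, −78 °C; then MeI, −78 → 0 °C
Reagents that add atoms: iodomethane, CI
Why: Second enolate alkylation: iodomethane attacks the planar enolate on the face opposite the adjacent C13 methyl, so the new methyl is trans and the arylmethyl group cis to it, which sets quaternary C14 by 1,2-induction.

Step 4
Reactants: 7 (3S,4R)-3-(2-methoxy-3-methylbenzyl)-3,4-dimethyldihydrofuran-2(3H)-one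
Product: 8 (2S,3R)-2-(2-methoxy-3-methylbenzyl)-2,3-dimethyl-4-(phenylselanyl)butanoic acid
Conditions: PhSeH, NaH, THF, 0 °C; then 7, 18-crown-6, DMF, 90 °C; aq. HCl
Reagents that add atoms: benzeneselenol (as its sodium salt), [SeH]c1ccccc1
Why: SN2 opening of the lactone at the O–CH2 carbon (C12) by the soft selenolate (alkyl–oxygen cleavage), which frees the C8 carboxyl and puts a radical leaving group on C12 without touching C13 or C14; the aryl methyl ether needs a much higher temperature for the same SN2 cleavage.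

Step 5
Reactants: 8 (2S,3R)-2-(2-methoxy-3-methylbenzyl)-2,3-dimethyl-4-(phenylselanyl)butanoic acid
Product: 9 (2S,3R)-2-(2-methoxy-3-methylbenzyl)-2,3-dimethyl-4-(phenylselanyl)butan-1-ol
Conditions: LiAlH4, THF, 0 → 50 °C; aq. NaOH work-up
Reagents that add atoms: none
Why: Hydride reduction of the carboxylic acid to the neopentyl primary alcohol; the aryl selenide and the aryl ether are inert to LiAlH4.

Step 6
Reactants: 9 (2S,3R)-2-(2-methoxy-3-methylbenzyl)-2,3-dimethyl-4-(phenylselanyl)butan-1-ol
Product: 10 (3RS,6S,7S)-8-hydroxy-7-(2-methoxy-3-methylbenzyl)-3,6,7-trimethyloctan-2-one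
Conditions: Bu3SnH (slow addition), AIBN (cat.), 3-methylbut-3-en-2-one (8 equiv), PhH, 80 °C
Reagents that add atoms: 3-methylbut-3-en-2-one, CC(=C)C(C)=O
Why: Giese reaction: the stannyl radical abstracts the phenylselanyl group, the primary C12 radical adds to the CH2 terminus of the enone and the α-keto radical is reduced by Bu3SnH, which forms C12–C11 and brings in C9, C10 and C5; C9 forms as both epimers, which is harmless because C9 is enolized in step 9.

Step 7
Reactants: 10 (3RS,6S,7S)-8-hydroxy-7-(2-methoxy-3-methylbenzyl)-3,6,7-trimethyloctan-2-one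
Product: 11 (2S,3S,6RS)-2-(2-methoxy-3-methylbenzyl)-2,3,6-trimethyl-7-oxooctanal
Conditions: Dess–Martin periodinane, CH2Cl2, 0 °C → rt
Reagents that add atoms: none
Why: Dess–Martin oxidation of the primary alcohol to the aldehyde, whose α-carbon is quaternary and cannot epimerize; the ketone is untouched.

Step 8
Reactants: 11 (2S,3S,6RS)-2-(2-methoxy-3-methylbenzyl)-2,3,6-trimethyl-7-oxooctanal
Product: 12 (2E,4S,5S,8RS)-4-(2-methoxy-3-methylbenzyl)-4,5,8-trimethyl-9-oxodec-2-enal
Conditions: Ph3P=CHCHO, PhMe, 100 °C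
Reagents that add atoms: (triphenylphosphoranylidene)acetaldehyde, O=CC=P(c1ccccc1)(c1ccccc1)c1ccccc1
Why: Wittig olefination with a stabilized formyl ylide gives the E enal; the ylide reacts with the aldehyde and not with the ketone.

Step 9
Reactants: 12 (2E,4S,5S,8RS)-4-(2-methoxy-3-methylbenzyl)-4,5,8-trimethyl-9-oxodec-2-enal
Product: 15 (4aR,5S,6S,8aR)-5-(2-methoxy-3-methylbenzyl)-5,6,8a-trimethyl-4a,5,6,7,8,8a-hexahydronaphthalen-1(4H)-one, via Michael-adduct keto aldehyde 13 (not isolated), via aldol β-hydroxy ketone 14 (not isolated)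
Conditions: KOH (0.3 equiv), MeOH, 0.01 M, 0 → 60 °C
Reagents that add atoms: none
Why: Under equilibrating base the more substituted enolate of the methyl ketone (C9=C10–O−) adds to the β-carbon C8 of the enal (intramolecular Michael addition, 6-(enolexo)-exo-trig) and closes ring C by forming C8–C9; proton transfer then gives the methyl-side enolate (C5), which attacks the freed aldehyde C6 (aldol addition, 6-(enolendo)-exo-trig) and closes ring B by forming C5–C6, and E1cB loss of water from 14 makes the sequence irreversible. The closest known reaction type is the Robinson-type Michael–aldol condensation of a ketone with an enal in its [3+3] (α,α′) sense, here run within one chain so that both rings form. C8 is expected to be set by attack on the enal face that places the arylmethyl group of the neighbouring quaternary C14 anti to the forming bond (equatorial in a chair-like transition state, with the C14 and C13 methyls axial), that is by the stereocenters made in steps 2 and 3. C9 is set in the same transition state: the smaller methyl takes the axial site and the acyl carbon C10 the equatorial one, trans to the equatorial CH2CHO arm on C8, which gives the trans ring fusion once ring B closes. The step needs enolate regioselectivity (only the C9 enolate reaches C8 through a six-membered transition state, and the enal has a quaternary γ-carbon and cannot enolize), aldol regioselectivity (the other pairing would give a cyclobutane) and facial selectivity at C8/C9, which rests on substrate control alone.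

Step 10
Reactants: 15 (4aR,5S,6S,8aR)-5-(2-methoxy-3-methylbenzyl)-5,6,8a-trimethyl-4a,5,6,7,8,8a-hexahydronaphthalen-1(4H)-one
Product: 17 (4aR,5S,6S,8aR)-5-(2-methoxy-3-methylbenzyl)-5,6,8a-trimethyl-3,4,4a,5,6,7,8,8a-octahydronaphthalen-1-yl trifluoromethanesulfonate, via lithium enolate 16 (not isolated)
Conditions: Li[HB(s-Bu)3] (L-Selectride), THF, −78 °C; then PhN(SO2CF3)2, −78 → 0 °C; aq. NH4Cl
Reagents that add atoms: N-phenylbis(trifluoromethanesulfonimide), O=S(=O)(N(c1ccccc1)S(=O)(=O)C(F)(F)F)C(F)(F)F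
Why: Conjugate (1,4) hydride reduction of the β-unsubstituted cyclohexenone by the bulky trialkylborohydride, the carbonyl being shielded by the adjacent quaternary C9, gives the C10–C5 enolate regiospecifically, and O-sulfonylation traps it as the alkenyl triflate.

Step 11
Reactants: 17 (4aR,5S,6S,8aR)-5-(2-methoxy-3-methylbenzyl)-5,6,8a-trimethyl-3,4,4a,5,6,7,8,8a-octahydronaphthalen-1-yl trifluoromethanesulfonate
Product: 18 ethyl 3-[(4aR,5S,6S,8aR)-5-(2-methoxy-3-methylbenzyl)-5,6,8a-trimethyl-3,4,4a,5,6,7,8,8a-octahydronaphthalen-1-yl]propanoate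
Conditions: BrZnCH2CH2CO2Et, Pd(PPh3)4 (5 mol %), THF, 60 °C
Reagents that add atoms: (3-ethoxy-3-oxopropyl)zinc bromide, CCOC(=O)CC[Zn]Br
Why: Negishi coupling of the alkenyl triflate with the zinc homoenolate, a reagent that tolerates its own ester, attaches C1–C3 to C10.

Step 12
Reactants: 18 ethyl 3-[(4aR,5S,6S,8aR)-5-(2-methoxy-3-methylbenzyl)-5,6,8a-trimethyl-3,4,4a,5,6,7,8,8a-octahydronaphthalen-1-yl]propanoate
Product: 20 ethyl 3-[(1S,2S,4aR,5S,6S,8aR)-2-hydroxy-5-(2-methoxy-3-methylbenzyl)-5,6,8a-trimethyldecahydronaphthalen-1-yl]propanoate, via C5 alkylborane 19 (not isolated)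
Conditions: BH3·THF, THF, 0 °C → rt; then 30% H2O2, aq. NaOAc, 0 °C → rt
Reagents that add atoms: hydrogen peroxide, OO
Why: Hydroboration–oxidation: boron adds to the less substituted C5 and hydrogen to C10 in a syn fashion from the face opposite the axial C9 methyl, which sets C10 (hydrogen trans to the C9 methyl, chain equatorial); the C5 carbinol center is removed in step 13.

Step 13
Reactants: 20 ethyl 3-[(1S,2S,4aR,5S,6S,8aR)-2-hydroxy-5-(2-methoxy-3-methylbenzyl)-5,6,8a-trimethyldecahydronaphthalen-1-yl]propanoate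
Product: 21 ethyl 3-[(1S,4aR,5S,6S,8aR)-5-(2-methoxy-3-methylbenzyl)-5,6,8a-trimethyl-2-oxodecahydronaphthalen-1-yl]propanoate
Conditions: Dess–Martin periodinane, CH2Cl2, rt
Reagents that add atoms: none
Why: Dess–Martin oxidation of the secondary alcohol to the C5 ketone under near-neutral conditions; C10 carries its chain in the more stable equatorial position, so enolization would not invert it.

Step 14
Reactants: 21 ethyl 3-[(1S,4aR,5S,6S,8aR)-5-(2-methoxy-3-methylbenzyl)-5,6,8a-trimethyl-2-oxodecahydronaphthalen-1-yl]propanoate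
Product: 22 ethyl 3-[(1S,4aR,5S,6S,8aR)-5-(2-methoxy-3-methylbenzyl)-5,6,8a-trimethyl-2-(propan-2-ylidene)decahydronaphthalen-1-yl]propanoate
Conditions: Me2CCl2, Mg, TiCl4, THF, 0 °C → rt
Reagents that add atoms: 2,2-dichloropropane, CC(C)(Cl)Cl
Why: Takai-type titanium-mediated alkylidenation (gem-dihalide, reducing metal, TiCl4): the non-basic titanium isopropylidene reagent converts the C5 ketone to the tetrasubstituted C5=C4 alkene with fixed double-bond position, faster than it attacks the ester and without enolizing C10.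

Step 15
Reactants: 22 ethyl 3-[(1S,4aR,5S,6S,8aR)-5-(2-methoxy-3-methylbenzyl)-5,6,8a-trimethyl-2-(propan-2-ylidene)decahydronaphthalen-1-yl]propanoate
Product: 24 3-[(1S,4aR,5S,6S,8aR)-5-(2-hydroxy-3-methylbenzyl)-5,6,8a-trimethyl-2-(propan-2-ylidene)decahydronaphthalen-1-yl]propanoic acid, via phenol ethyl ester 23 (not isolated)
Conditions: NaSEt, DMF, 130 °C; then aq. NaOH, 60 °C; aq. HCl
Reagents that add atoms: sodium hydroxide, [Na+].[OH-]
Why: SN2 demethylation of the aryl methyl ether by ethanethiolate, then saponification of the ethyl ester in the same flask; the tetrasubstituted alkene and all stereocenters are inert to both.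

Step 16
Reactants: 24 3-[(1S,4aR,5S,6S,8aR)-5-(2-hydroxy-3-methylbenzyl)-5,6,8a-trimethyl-2-(propan-2-ylidene)decahydronaphthalen-1-yl]propanoic acid
Product: 25 3-[(1S,4aR,5S,6S,8aR)-5,6,8a-trimethyl-5-[(5-methyl-3,6-dioxocyclohexa-1,4-dien-1-yl)methyl]-2-(propan-2-ylidene)decahydronaphthalen-1-yl]propanoic acid (CNP0271365.1)
Conditions: K2[ON(SO3)2] (2.2 equiv), KH2PO4, acetone–H2O, rt
Reagents that add atoms: potassium nitrosodisulfonate, [K+].[K+].[O]N(S(=O)(=O)[O-])S(=O)(=O)[O-]
Why: Teuber oxidation: the nitrosodisulfonate radical oxidizes the 2,6-dialkylphenol at its free para position to the 2,6-dialkyl-1,4-benzoquinone; the carboxylate and the alkene do not react.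

**Compound list**

1 | 2,6-dimethylanisole | COc1c(C)cccc1C | starting material
2 | 1-(bromomethyl)-2-methoxy-3-methylbenzene | COc1c(C)cccc1CBr | intermediate
3 | (R)-4-methyldihydrofuran-2(3H)-one | O=C1C[C@@H](C)CO1 | starting material
4 | lithium enolate of 3 (lithium (R)-4-methyl-4,5-dihydrofuran-2-olate) | [Li+].[O-]C1=C[C@@H](C)CO1 | intermediate
5 | (3R,4R)-3-(2-methoxy-3-methylbenzyl)-4-methyldihydrofuran-2(3H)-one (trans) | COc1c(C)cccc1C[C@H]1C(=O)OC[C@@H]1C | intermediate
6 | lithium enolate of 5 (C3 planar, C4 R) | [Li+].[O-]C1=C(Cc2cccc(C)c2OC)[C@@H](C)CO1 | intermediate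
7 | (3S,4R)-3-(2-methoxy-3-methylbenzyl)-3,4-dimethyldihydrofuran-2(3H)-one (methyls trans) | COc1c(C)cccc1C[C@]1(C)C(=O)OC[C@@H]1C | intermediate
8 | (2S,3R)-2-(2-methoxy-3-methylbenzyl)-2,3-dimethyl-4-(phenylselanyl)butanoic acid | COc1c(C)cccc1C[C@](C)(C(=O)O)[C@@H](C)C[Se]c1ccccc1 | intermediate
9 | (2S,3R)-2-(2-methoxy-3-methylbenzyl)-2,3-dimethyl-4-(phenylselanyl)butan-1-ol | COc1c(C)cccc1C[C@](C)(CO)[C@@H](C)C[Se]c1ccccc1 | intermediate
10 | (3RS,6S,7S)-8-hydroxy-7-(2-methoxy-3-methylbenzyl)-3,6,7-trimethyloctan-2-one | COc1c(C)cccc1C[C@](C)(CO)[C@@H](C)CCC(C)C(C)=O | intermediate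
11 | (2S,3S,6RS)-2-(2-methoxy-3-methylbenzyl)-2,3,6-trimethyl-7-oxooctanal | COc1c(C)cccc1C[C@](C)(C=O)[C@@H](C)CCC(C)C(C)=O | intermediate
12 | (2E,4S,5S,8RS)-4-(2-methoxy-3-methylbenzyl)-4,5,8-trimethyl-9-oxodec-2-enal | COc1c(C)cccc1C[C@](C)(/C=C/C=O)[C@@H](C)CCC(C)C(C)=O | intermediate
13 | 2-[(1R,2R,5S,6S)-2-acetyl-6-(2-methoxy-3-methylbenzyl)-2,5,6-trimethylcyclohexyl]acetaldehyde (Michael adduct, ring C closed) | COc1c(C)cccc1C[C@]2(C)[C@@H](CC=O)[C@](C)(C(C)=O)CC[C@@H]2C | intermediate
14 | (4aR,5S,6S,8aR)-3-hydroxy-5-(2-methoxy-3-methylbenzyl)-5,6,8a-trimethyloctahydronaphthalen-1(2H)-one (aldol, both C3 epimers) | COc1c(C)cccc1C[C@]2(C)[C@H]3CC(O)CC(=O)[C@]3(C)CC[C@@H]2C | intermediate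
15 | (4aR,5S,6S,8aR)-5-(2-methoxy-3-methylbenzyl)-5,6,8a-trimethyl-4a,5,6,7,8,8a-hexahydronaphthalen-1(4H)-one (trans-fused) | COc1c(C)cccc1C[C@]2(C)[C@H]3CC=CC(=O)[C@]3(C)CC[C@@H]2C | intermediate
16 | lithium (4aR,5S,6S,8aR)-5-(2-methoxy-3-methylbenzyl)-5,6,8a-trimethyl-3,4,4a,5,6,7,8,8a-octahydronaphthalen-1-olate | COc1c(C)cccc1C[C@]2(C)[C@H]3CCC=C([O-])[C@]3(C)CC[C@@H]2C.[Li+] | intermediate
17 | (4aR,5S,6S,8aR)-5-(2-methoxy-3-methylbenzyl)-5,6,8a-trimethyl-3,4,4a,5,6,7,8,8a-octahydronaphthalen-1-yl trifluoromethanesulfonate | COc1c(C)cccc1C[C@]2(C)[C@H]3CCC=C(OS(=O)(=O)C(F)(F)F)[C@]3(C)CC[C@@H]2C | intermediate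
18 | ethyl 3-[(4aR,5S,6S,8aR)-5-(2-methoxy-3-methylbenzyl)-5,6,8a-trimethyl-3,4,4a,5,6,7,8,8a-octahydronaphthalen-1-yl]propanoate | COc1c(C)cccc1C[C@]2(C)[C@H]3CCC=C(CCC(=O)OCC)[C@]3(C)CC[C@@H]2C | intermediate
19 | C5 alkylborane from 18 (BH2 on C5 and new H on C10 both on the face opposite the C9 methyl) | COc1c(C)cccc1C[C@]2(C)[C@H]3CC[C@H](B)[C@@H](CCC(=O)OCC)[C@]3(C)CC[C@@H]2C | intermediate
20 | ethyl 3-[(1S,2S,4aR,5S,6S,8aR)-2-hydroxy-5-(2-methoxy-3-methylbenzyl)-5,6,8a-trimethyldecahydronaphthalen-1-yl]propanoate | COc1c(C)cccc1C[C@]2(C)[C@H]3CC[C@H](O)[C@@H](CCC(=O)OCC)[C@]3(C)CC[C@@H]2C | intermediate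
21 | ethyl 3-[(1S,4aR,5S,6S,8aR)-5-(2-methoxy-3-methylbenzyl)-5,6,8a-trimethyl-2-oxodecahydronaphthalen-1-yl]propanoate | COc1c(C)cccc1C[C@]2(C)[C@H]3CCC(=O)[C@@H](CCC(=O)OCC)[C@]3(C)CC[C@@H]2C | intermediate
22 | ethyl 3-[(1S,4aR,5S,6S,8aR)-5-(2-methoxy-3-methylbenzyl)-5,6,8a-trimethyl-2-(propan-2-ylidene)decahydronaphthalen-1-yl]propanoate | COc1c(C)cccc1C[C@]2(C)[C@H]3CCC(=C(C)C)[C@@H](CCC(=O)OCC)[C@]3(C)CC[C@@H]2C | intermediate
23 | ethyl 3-[(1S,4aR,5S,6S,8aR)-5-(2-hydroxy-3-methylbenzyl)-5,6,8a-trimethyl-2-(propan-2-ylidene)decahydronaphthalen-1-yl]propanoate (present as its sodium phenolate) | Oc1c(C)cccc1C[C@]2(C)[C@H]3CCC(=C(C)C)[C@@H](CCC(=O)OCC)[C@]3(C)CC[C@@H]2C | intermediate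
24 | 3-[(1S,4aR,5S,6S,8aR)-5-(2-hydroxy-3-methylbenzyl)-5,6,8a-trimethyl-2-(propan-2-ylidene)decahydronaphthalen-1-yl]propanoic acid | Oc1c(C)cccc1C[C@]2(C)[C@H]3CCC(=C(C)C)[C@@H](CCC(=O)O)[C@]3(C)CC[C@@H]2C | intermediate
25 | 3-[(1S,4aR,5S,6S,8aR)-5,6,8a-trimethyl-5-[(5-methyl-3,6-dioxocyclohexa-1,4-dien-1-yl)methyl]-2-(propan-2-ylidene)decahydronaphthalen-1-yl]propanoic acid | CC1=CC(=O)C=C(C[C@]2(C)[C@H]3CCC(=C(C)C)[C@@H](CCC(=O)O)[C@]3(C)CC[C@@H]2C)C1=O | target

**Step count and risks**

Total step count: 16. Longest linear sequence: 16 (1 → 25 through steps 1–16; lactone 3 enters in step 2).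

Steps most likely to fail:

1. Step 9. Ring C may close through the other chair (arylmethyl axial), that is by attack on the opposite enal face, which would give the C8/C9 diastereomeric series; a rough conformational estimate does not clearly favor either chair. The bimolecular aldol condensation of the methyl ketone with the enal may also outrun the hindered Michael closure. The fallback sets out from 12 and returns at 15. Compound 12 is converted with Me3SiOSO2CF3/Et3N into the more substituted silyl enol ether F1. An intramolecular Mukaiyama–Michael addition under iminium catalysis by a chiral imidazolidinone salt, chosen so that its shielding group blocks the unwanted enal face, then closes ring C under catalyst control and gives keto aldehyde 13, now isolated. Pyrrolidinium acetate finally effects the aldol condensation of 13 to 15, so the two bonds are made in separate, individually controlled steps.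

2. Step 14. The alkylidenation may be slow or incomplete at the hindered ketone, the ketone may be reduced or enolized instead, or the ester may be attacked. The fallback sets out from 21 and returns at 22. Kinetic deprotonation of 21 at C6 with KN(SiMe3)2 and trapping with PhN(SO2CF3)2 gives the enol triflate F2. Suzuki–Miyaura coupling with isopropenylboronic acid pinacol ester (Pd(PPh3)4, K3PO4) gives the 2-substituted 1,3-diene F3. 1,4-Hydrogenation with H2 and (η6-naphthalene)Cr(CO)3 adds hydrogen to C6 and to the terminal methylene and leaves the C5=C4 double bond, which is 22.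

3. Step 8. Olefination of the neopentyl aldehyde by the weakly nucleophilic formyl ylide may be sluggish, and the enal formed may be homologated a second time. The fallback sets out from 11 and returns at 12. Horner–Wadsworth–Emmons reaction of 11 with (EtO)2P(O)CH2CO2Et (LiCl, DBU) gives the keto enoate F4. i-Bu2AlH reduces ester and ketone to the diol F5. Dess–Martin periodinane oxidizes both carbinols and returns keto enal 12.

**Further compounds**

F1 | step 9 | (2E,4S,5S)-4-(2-methoxy-3-methylbenzyl)-4,5,8-trimethyl-9-[(trimethylsilyl)oxy]deca-2,8-dienal | COc1c(C)cccc1C[C@](C)(/C=C/C=O)[C@@H](C)CCC(C)=C(C)O[Si](C)(C)C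
F2 | step 14 | ethyl 3-[(1S,4aR,5S,6S,8aR)-5-(2-methoxy-3-methylbenzyl)-5,6,8a-trimethyl-2-(trifluoromethanesulfonyloxy)-1,4,4a,5,6,7,8,8a-octahydronaphthalen-1-yl]propanoate | COc1c(C)cccc1C[C@]2(C)[C@H]3CC=C(OS(=O)(=O)C(F)(F)F)[C@@H](CCC(=O)OCC)[C@]3(C)CC[C@@H]2C
F3 | step 14 | ethyl 3-[(1S,4aR,5S,6S,8aR)-5-(2-methoxy-3-methylbenzyl)-5,6,8a-trimethyl-2-(prop-1-en-2-yl)-1,4,4a,5,6,7,8,8a-octahydronaphthalen-1-yl]propanoate | COc1c(C)cccc1C[C@]2(C)[C@H]3CC=C(C(C)=C)[C@@H](CCC(=O)OCC)[C@]3(C)CC[C@@H]2C
F4 | step 8 | ethyl (2E,4S,5S,8RS)-4-(2-methoxy-3-methylbenzyl)-4,5,8-trimethyl-9-oxodec-2-enoate | COc1c(C)cccc1C[C@](C)(/C=C/C(=O)OCC)[C@@H](C)CCC(C)C(C)=O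
F5 | step 8 | (2E,4S,5S)-4-(2-methoxy-3-methylbenzyl)-4,5,8-trimethyldec-2-ene-1,9-diol (mixture at C8 and C9) | COc1c(C)cccc1C[C@](C)(/C=C/CO)[C@@H](C)CCC(C)C(C)O
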